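## Structural features

The target is a 2,3-dihydro-1-benzofuran: a benzo ring fused through C3a–C7a to a dihydrofuran ring (O1, C2, C3). C2 carries a 4-hydroxyphenyl group, C3 a 2,4-dihydroxybenzoyl group, and C5 a 3-(2,4-dihydroxyphenyl)-3-oxopropyl chain. C2 and C3 are adjacent stereocentres, both S, with the aryl and aroyl groups trans on the five-membered ring. C3–H is benzylic and α to a ketone and can epimerise, although trans is the more stable arrangement. O1–C2 is a benzylic aryl ether that a free para-phenol can ionise to a para-quinone methide and that palladium can hydrogenolyse. The five phenols and two aryl ketones exclude strongly basic, strongly Lewis-acidic or forcing reductive conditions late in the route. The real difficulty is fixing the absolute configuration of the trans C2/C3 pair and keeping it through the attachment of two resorcinol ketones and the deprotection. The key step uses the fact that the ether bond O1–C7a lies para to C5: a formyl group at C5 activates a fluoride at C7a for displacement by the C2 oxygen and is also the anchor for the C5 chain.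

## Logic of the disconnections

27 to 26. The five O–CH2Ph bonds are cut and the saturated Cα–Cβ bond of the C5 chain is traced back to a C=C bond. One neutral hydrogenation then does both jobs, and no acid or base meets the free 4-hydroxyphenyl group beside O1–C2. All phenols become identically masked and the chain becomes an enone. The forward step must stop before the O1–C2 ether or the aryl ketones are reduced.

26 to 20 and 25. The chain C=C bond is cut between the carbon on C5 and the carbon α to the chain ketone. The C5 formyl group is already present because the key step needs it. This removes one complete resorcinol ketone in a convergent way. The forward step must olefinate the aldehyde beside the C3 ketone without a base that could enolise C3, which calls for a stabilised, non-basic ylide.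

25 to 23, 22 and 21. The P–C bond, the C–Br bond and two O–benzyl bonds are cut in turn. This leads to a cheap resorcinol ketone. The forward bromination must go at the methyl group and not on the electron-rich ring.

20 to 15 and 17 (through 18 and 19). The bond between the C3 carbonyl carbon and its resorcinol ring is cut. This returns the C3 substituent to the carboxylic acid level that the key step requires. It removes the second resorcinol unit. The forward acyl transfer must spare the formyl group and must not enolise the acyl donor, which points to an arylzinc under palladium catalysis.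

17 to 16. Two O–benzyl bonds are cut. The forward step is a plain double etherification.

15 to 14. The aryl ether bond O1–C7a is cut. It lies para to the formyl group, so a fluoride at C7a can be displaced, and neither stereocentre lies on the bond. The bicycle opens to an acyclic β-hydroxy acid, so the stereochemical problem becomes an aldol problem. The forward step needs the alkoxide to attack C7a in preference to every other base-induced pathway.

14 to 11 (through 13 and 12). The acyl–N bond to the auxiliary and the two C–O bonds of the acetal are restored. The forward order matters: peroxide must be gone before the formyl group is freed, and the acid used for unmasking must not ionise the alkoxybenzylic carbinol.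

11 to 7 and 8 (through 10 and 9). The Cα–Cβ bond of the propanoyl chain is cut; it becomes C3–C2 of the ring. Both stereocentres then arise in one step from two simple pieces. The forward step needs a Z-enolate, a closed transition state (syn) and facial control by the auxiliary, and the acetal must survive the boron triflate.

7 to 4 and 5 (through 6). The N–acyl bond is cut. The forward acylation must avoid strong base at the acidic benzylic methylene.

4 to 3, 2 and 1. The ester O–ethyl bond, the aryl–CH2 bond and the acetal are cut in turn. This leads to a cheap bromofluorobenzaldehyde whose bromide marks the site of the acetic acid unit. The forward coupling must use C–Br and leave C–F, and must give the monoacid without an acidic decarboxylation that would endanger the acetal.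

## Other disconnections considered

Alternative 1: The cut is C3–C3a, with the dihydrofuran ring traced back to the pyranone ring of the flavanone (2S)-6-bromo-2-[4-(tosyloxy)phenyl]-2,3-dihydro-4H-chromen-4-one A2. In the forward step a diacetoxyiodoarene (trivalent iodine) in acidified orthoformate iodinates C3 of the enol ether, and the fused arene carbon migrates from C4 to C3 as the iodoarene leaves. This gives the ring-contracted ester methyl (2S,3S)-trans-5-bromo-2-[4-(tosyloxy)phenyl]-2,3-dihydro-1-benzofuran-3-carboxylate A1.
- In favour: the transformation belongs to a known class, C2 is not touched, and anti migration should give the trans ester. No auxiliary is needed. A1 should be reachable in fewer steps than 15, and on that count this alternative is the better one.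
- Against: under strong acid a flavanone can open reversibly to its hydroxychalcone, which would erode the configuration of A2. Oxidation to flavone-type products and migration of the C2 aryl group compete with the ring contraction. The tosylate needed to restrain the C2 aryl group must later be removed with a strong nucleophile or base on a base-sensitive molecule. The C5 bromide needs a palladium coupling with an unstable aryl vinyl ketone.
- Comparison: both plans give a C3 carboxyl-level group and a C5 handle. The chosen closure has spectator stereocentres and one plausible pathway, whereas A1 arises from a cationic rearrangement with several competing branches. Once the ester hydrolysis and the tosylate exchange are counted, overall step economy is about equal.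

Alternative 2: The cuts are C3a–C4 and C5–C6, so the benzo ring is built last. The precursor is the furopyranone (2S,3S)-3-[2,4-bis(benzyloxy)benzoyl]-2-[4-(benzyloxy)phenyl]-2,3-dihydro-4H-furo[3,2-c]pyran-4-one A3. On heating, its 2-pyranone diene should add propynal A4 across its termini, and the bridged lactone should then lose CO2. The product is (2S,3S)-3-[2,4-bis(benzyloxy)benzoyl]-2-[4-(benzyloxy)phenyl]-2,3-dihydro-1-benzofuran-5-carbaldehyde A5, which is the same structure as 20.
- In favour: the donor oxygen at C7a should steer the formyl carbon of A4 to C5, and loss of CO2 is irreversible. The C3 ketone is already in place, and the endgame would be the two last steps of the chosen route. On convergence and on the number of steps after the key step this alternative is the equal or the better of the chosen plan.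
- Against: pyranone cycloadditions with alkynes need high temperature, at which A4 polymerises. In A3 the leaving group of a ring-opening elimination at C3 is a vinylogous carboxylate, far better than a phenoxide, so the configuration at C2 is at greater risk. No reliable enantioselective route to A3 is evident, and the pyranone building block must lack a substituent at the carbon that becomes C6.
- Comparison: the stereochemical problem is moved to a less tractable heterocycle and is not solved by the key step. The chosen plan solves it by auxiliary control before any ring exists. Total step economy cannot be judged better while the route to A3 is open.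

Alternative 3: The cut is O1–C2. The substrate is the enone 1-[2,4-bis(benzyloxy)phenyl]-2-(5-bromo-2-hydroxyphenyl)-3-(4-hydroxyphenyl)prop-2-en-1-one A6. A chiral BINOL-derived phosphoric acid should turn A6 into its para-quinone methide tautomer 4-{3-[2,4-bis(benzyloxy)phenyl]-2-(5-bromo-2-hydroxyphenyl)-3-oxopropylidene}cyclohexa-2,5-dien-1-one A7. The ortho phenol oxygen then adds to C2 in a five-membered exo closure, giving [2,4-bis(benzyloxy)phenyl][(2S,3S)-5-bromo-2-(4-hydroxyphenyl)-2,3-dihydro-1-benzofuran-3-yl]methanone A8.
- In favour: the method is catalytic and needs no auxiliary. The C3 ketone is present from the start, and the free 4-hydroxyphenyl group is used productively. C3 can equilibrate to trans once C2 is set, so only C2 needs catalyst control. In step count and atom economy this alternative is the better one.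
- Against: the tautomerisation to A7 is uphill, and its control by the catalyst is uncertain for this substrate class. The free para-phenol in A8 lets O1–C2 re-ionise under the same acid, so the configuration at C2 could be lost after it is set. The bromide again needs a coupling with an aryl vinyl ketone, now beside a free phenol.
- Comparison: the chosen plan is longer but forms O1–C7a, a bond that cannot re-ionise, and takes its configuration from a dependable auxiliary aldol. Alternative 3 is shorter but stakes the configuration on a reversible step.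

Key step: step 7

Remark on the chemistry: ring positions follow 2,3-dihydro-1-benzofuran (O1, C2, C3, C3a, C4 to C7, C7a). The SMILES string of the target was re-derived as 2S,3S with the C2 aryl and C3 aroyl groups trans. The (4S)-benzyloxazolidinone is the enantiomer that gives this series in the boron aldol, and the syn adduct maps onto the trans ring, so no structure needed correction. Design choices made for safety are these:
- a cyclic acetal that is unmasked only after the peroxide step;
- a zinc ester enolate arylation that gives the monoester directly, so that no acidic decarboxylation is needed;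
- DMSO in the key step, so that no amine from an amide solvent competes for the fluoride;
- a neutral acid chloride formation;
- benzyl ethers throughout, which keep O1–C2 from ionising until the final neutral hydrogenation.

## Steps

Step 1
Reactants: 1 3-bromo-4-fluorobenzaldehyde
Product: 2 2-(3-bromo-4-fluorophenyl)-1,3-dioxolane
Conditions: HOCH2CH2OH, p-TsOH·H2O (cat.), toluene, reflux, Dean–Stark
Reagents that add atoms: ethane-1,2-diol, OCCO
Why: Acid-catalysed acetalisation with azeotropic removal of water; the cyclic acetal hides the formyl group from the organozinc, enolate and hydroperoxide steps and is inert to base.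

Step 2
Reactants: 2 2-(3-bromo-4-fluorophenyl)-1,3-dioxolane
Product: 3 ethyl 2-[5-(1,3-dioxolan-2-yl)-2-fluorophenyl]acetate
Conditions: BrZnCH2CO2Et (from BrCH2CO2Et, Zn, TMSCl cat.), Pd2(dba)3 (cat.), XPhos, THF, 60 °C
Reagents that add atoms: ethyl bromoacetate, BrCC(=O)OCC
Why: Palladium-catalysed Negishi-type arylation of a Reformatsky reagent; oxidative addition should occur at C–Br and not at C–F, and the neutral zinc enolate tolerates the acetal and gives the monoester directly.

Step 3
Reactants: 3 ethyl 2-[5-(1,3-dioxolan-2-yl)-2-fluorophenyl]acetate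
Product: 4 2-[5-(1,3-dioxolan-2-yl)-2-fluorophenyl]acetic acid
Conditions: LiOH·H2O, THF/H2O, rt; 10% aq. citric acid to pH 4, 0 °C
Reagents that add atoms: lithium hydroxide, [Li+].[OH-]
Why: Ester saponification; the acetal is inert to hydroxide, and the brief cold work-up at pH 4 is far too weakly acidic to hydrolyse an aryl dioxolane.

Step 4
Reactants: 4 2-[5-(1,3-dioxolan-2-yl)-2-fluorophenyl]acetic acid; 5 (4S)-4-benzyl-1,3-oxazolidin-2-one
Product: 7 (4S)-4-benzyl-3-{2-[5-(1,3-dioxolan-2-yl)-2-fluorophenyl]acetyl}-1,3-oxazolidin-2-one, via mixed pivalic anhydride 6 (not isolated)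
Conditions: PivCl, Et3N, THF, −20 °C; then LiCl, 5, −20 °C → rt
Reagents that add atoms: pivaloyl chloride, CC(C)(C)C(Cl)=O (its atoms stay in 6 only)
Why: N-Acylation of the oxazolidinone through a mixed anhydride with lithium chloride and amine activation; the nucleophile should attack the less hindered arylacetyl carbonyl, and no strong base meets the acidic benzylic methylene.

Step 5
Reactants: 7 (4S)-4-benzyl-3-{2-[5-(1,3-dioxolan-2-yl)-2-fluorophenyl]acetyl}-1,3-oxazolidin-2-one; 8 4-(benzyloxy)benzaldehyde
Product: 11 (4S)-4-benzyl-3-{(2S,3S)-3-[4-(benzyloxy)phenyl]-2-[5-(1,3-dioxolan-2-yl)-2-fluorophenyl]-3-hydroxypropanoyl}-1,3-oxazolidin-2-one, via dibutylboron Z-enolate 9 (not isolated), via dibutylboron aldolate 10 (not isolated)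
Conditions: Bu2BOTf, i-Pr2NEt, CH2Cl2, −78 → 0 °C; 8, −78 → 0 °C; pH 7 buffer, MeOH, 30% H2O2, 0 °C
Reagents that add atoms: dibutylboron trifluoromethanesulfonate, CCCCB(CCCC)OS(=O)(=O)C(F)(F)F (boron and butyl groups stay in 9 and 10 only)
Why: Evans boron syn-aldol: soft enolisation gives the Z-enolate 9, which should react through a closed Zimmerman–Traxler chair with the aldehyde aryl group equatorial (syn); the dipole-opposed (4S)-auxiliary leaves open only the enolate face away from its benzyl group, which sets both new centres as S. The buffered peroxide work-up only cleaves the B–O bond of 10, and cyclic acetals normally survive amine-buffered boron triflate at low temperature.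

Step 6
Reactants: 11 (4S)-4-benzyl-3-{(2S,3S)-3-[4-(benzyloxy)phenyl]-2-[5-(1,3-dioxolan-2-yl)-2-fluorophenyl]-3-hydroxypropanoyl}-1,3-oxazolidin-2-one
Product: 14 (2S,3S)-3-[4-(benzyloxy)phenyl]-2-(2-fluoro-5-formylphenyl)-3-hydroxypropanoic acid, via peroxy acid 12 (not isolated), via acetal acid 13 (not isolated)
Conditions: LiOH, 30% H2O2, THF/H2O, 0 °C; aq. Na2SO3; CH2Cl2 wash; then 1 M HCl to pH 1, THF/H2O, rt
Reagents that add atoms: hydrogen peroxide, OO; water, O
Why: Hydroperoxide hydrolysis of the imide at the exocyclic carbonyl gives 12, which sulfite reduces to 13 while the formyl group is still masked against peroxide. Specific-acid hydrolysis of the aryl dioxolane at pH 1 should be far faster than ionisation of the alkoxybenzylic carbinol, whose cation is destabilised by the neighbouring carboxyl-bearing carbon, so both stereocentres should stay untouched.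

Step 7
Reactants: 14 (2S,3S)-3-[4-(benzyloxy)phenyl]-2-(2-fluoro-5-formylphenyl)-3-hydroxypropanoic acid
Product: 15 (2S,3S)-2-[4-(benzyloxy)phenyl]-5-formyl-2,3-dihydro-1-benzofuran-3-carboxylic acid
Conditions: Cs2CO3 (3 equiv), dry DMSO (0.05 M), 60 °C; then cold 1 M HCl to pH 3
Reagents that add atoms: none
Why: Cs2CO3 forms the carboxylate and, reversibly, the alkoxide of 14; the alkoxide oxygen adds to C7a, the fluorine-bearing carbon para to the formyl group, giving an anionic σ-adduct stabilised through the formyl group, and fluoride then leaves (intramolecular nucleophilic aromatic substitution by addition–elimination). The closest known reaction type is the displacement of fluoride from 4-fluorobenzaldehyde-type arenes by alkoxides, in its intramolecular form giving 2,3-dihydrobenzofurans. The dihydrofuran ring closes in a five-membered exo mode at the arene carbon (O1 to C7a), with C3a–C7a already in place. No new stereocentre is formed: no bond to C2 or C3 is made or broken, so the S,S syn-aldol array is carried over and appears as the 2,3-trans ring because O1 and C3a become ring members. The step needs attack by the alkoxide in preference to the carboxylate (which could also close a five-membered ring), to addition at the formyl group, and to retro-aldol cleavage or dehydration. The much higher nucleophilicity of the alkoxide and the reversibility of hemiacetal formation secure the first two, and retro-aldol or E1cB loss of water would require a carbanion α to a carboxylate, which secures the third. DMSO and dry conditions keep dimethylamine and hydroxide away from the activated fluoride.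

Step 8
Reactants: 16 4-bromobenzene-1,3-diol (4-bromoresorcinol)
Product: 17 2,4-bis(benzyloxy)-1-bromobenzene
Conditions: BnBr, K2CO3, DMF, 60 °C
Reagents that add atoms: benzyl bromide, BrCc1ccccc1
Why: Williamson etherification of both phenols; benzyl ethers tolerate the organometallic step and are removed at the end under neutral conditions.

Step 9
Reactants: 15 (2S,3S)-2-[4-(benzyloxy)phenyl]-5-formyl-2,3-dihydro-1-benzofuran-3-carboxylic acid; 17 2,4-bis(benzyloxy)-1-bromobenzene
Product: 20 (2S,3S)-3-[2,4-bis(benzyloxy)benzoyl]-2-[4-(benzyloxy)phenyl]-2,3-dihydro-1-benzofuran-5-carbaldehyde, via acid chloride 18 (not isolated), via arylzinc chloride 19 (not isolated)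
Conditions: 15, Me2C=C(Cl)NMe2, CH2Cl2, 0 °C → rt; separately 17, n-BuLi, THF, −78 °C, then ZnCl2, −78 → 0 °C; combine, Pd(PPh3)4 (cat.), THF, 0 °C → rt
Reagents that add atoms: 1-chloro-N,N,2-trimethylprop-1-en-1-amine, CC(C)=C(Cl)N(C)C (chlorine stays in 18 only); zinc dichloride, Cl[Zn]Cl (zinc and chlorine stay in 19 only)
Why: Negishi acylation: zerovalent palladium inserts into the C–Cl bond of 18 much faster than the arylzinc adds to an aldehyde, so the formyl group should survive. The acid chloride is made with Ghosez's reagent without acid or base, so neither a ketene nor ionisation of O1–C2 is provoked, and any epimerisation at C3 would return to the more stable trans isomer.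

Step 10
Reactants: 21 1-(2,4-dihydroxyphenyl)ethan-1-one
Product: 22 1-[2,4-bis(benzyloxy)phenyl]ethan-1-one
Conditions: BnBr, K2CO3, KI (cat.), DMF, 80 °C
Reagents that add atoms: benzyl bromide, BrCc1ccccc1
Why: Williamson etherification; the hydrogen-bonded ortho phenol needs the higher temperature and iodide catalysis.

Step 11
Reactants: 22 1-[2,4-bis(benzyloxy)phenyl]ethan-1-one
Product: 23 1-[2,4-bis(benzyloxy)phenyl]-2-bromoethan-1-one
Conditions: CuBr2, EtOAc/CHCl3, reflux
Reagents that add atoms: copper dibromide, Br[Cu]Br
Why: α-Bromination of an aryl methyl ketone through its copper enolate; this heterogeneous reagent brominates the methyl group and should leave the electron-rich ring alone.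

Step 12
Reactants: 23 1-[2,4-bis(benzyloxy)phenyl]-2-bromoethan-1-one
Product: 25 1-[2,4-bis(benzyloxy)phenyl]-2-(triphenyl-λ5-phosphanylidene)ethan-1-one, via phosphonium bromide 24 (not isolated)
Conditions: PPh3, toluene, 60 °C; then 2 M NaOH, CH2Cl2/H2O, rt
Reagents that add atoms: triphenylphosphine, c1ccc(cc1)P(c1ccccc1)c1ccccc1
Why: SN2 alkylation of the phosphine at the primary bromide, then deprotonation of the acidic phosphonium salt to the stabilised keto ylide, which is stable to water and can be stored.

Step 13
Reactants: 20 (2S,3S)-3-[2,4-bis(benzyloxy)benzoyl]-2-[4-(benzyloxy)phenyl]-2,3-dihydro-1-benzofuran-5-carbaldehyde; 25 1-[2,4-bis(benzyloxy)phenyl]-2-(triphenyl-λ5-phosphanylidene)ethan-1-one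
Product: 26 (2E)-1-[2,4-bis(benzyloxy)phenyl]-3-{(2S,3S)-3-[2,4-bis(benzyloxy)benzoyl]-2-[4-(benzyloxy)phenyl]-2,3-dihydro-1-benzofuran-5-yl}prop-2-en-1-one
Conditions: toluene, 100 °C
Reagents that add atoms: none
Why: Wittig olefination with a stabilised ylide, which should react only with the aldehyde and not with the hindered C3 ketone, should give the E-enone, and is too weak a base to enolise C3. The benzyl ether on the C2 aryl group keeps O1–C2 from ionising on heating.

Step 14
Reactants: 26 (2E)-1-[2,4-bis(benzyloxy)phenyl]-3-{(2S,3S)-3-[2,4-bis(benzyloxy)benzoyl]-2-[4-(benzyloxy)phenyl]-2,3-dihydro-1-benzofuran-5-yl}prop-2-en-1-one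
Product: 27 1-(2,4-dihydroxyphenyl)-3-[(2S,3S)-3-(2,4-dihydroxybenzoyl)-2-(4-hydroxyphenyl)-2,3-dihydro-1-benzofuran-5-yl]propan-1-one
Conditions: H2 (1 atm), 10% Pd/C, THF/EtOAc, rt, stopped after six equivalents of H2
Reagents that add atoms: none
Why: Catalytic hydrogenation of the enone C=C bond and hydrogenolysis of the five primary benzyl aryl ethers in one neutral operation. The hindered secondary cyclic ether O1–C2 and the electron-rich aryl ketones should react more slowly, and no acid or base is present to ionise O1–C2 once the para-phenol is free.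

## Compound list

1 | 3-bromo-4-fluorobenzaldehyde | O=Cc1ccc(F)c(Br)c1 | starting material
2 | 2-(3-bromo-4-fluorophenyl)-1,3-dioxolane | Fc1ccc(cc1Br)C1OCCO1 | intermediate
3 | ethyl 2-[5-(1,3-dioxolan-2-yl)-2-fluorophenyl]acetate | CCOC(=O)Cc1cc(ccc1F)C1OCCO1 | intermediate
4 | 2-[5-(1,3-dioxolan-2-yl)-2-fluorophenyl]acetic acid | OC(=O)Cc1cc(ccc1F)C1OCCO1 | intermediate
5 | (4S)-4-benzyl-1,3-oxazolidin-2-one | O=C1N[C@@H](Cc2ccccc2)CO1 | starting material
6 | 2-[5-(1,3-dioxolan-2-yl)-2-fluorophenyl]acetic 2,2-dimethylpropanoic anhydride | CC(C)(C)C(=O)OC(=O)Cc1cc(ccc1F)C1OCCO1 | intermediate (not isolated)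
7 | (4S)-4-benzyl-3-{2-[5-(1,3-dioxolan-2-yl)-2-fluorophenyl]acetyl}-1,3-oxazolidin-2-one | O=C(Cc1cc(ccc1F)C1OCCO1)N1[C@@H](Cc2ccccc2)COC1=O | intermediate
8 | 4-(benzyloxy)benzaldehyde | O=Cc1ccc(OCc2ccccc2)cc1 | starting material
9 | (4S)-4-benzyl-3-{(Z)-1-[(dibutylboranyl)oxy]-2-[5-(1,3-dioxolan-2-yl)-2-fluorophenyl]ethenyl}-1,3-oxazolidin-2-one | CCCCB(CCCC)O/C(=C\c1cc(ccc1F)C1OCCO1)N1[C@@H](Cc2ccccc2)COC1=O | intermediate (not isolated)
10 | (4S)-4-benzyl-3-{(2S,3S)-3-[4-(benzyloxy)phenyl]-3-[(dibutylboranyl)oxy]-2-[5-(1,3-dioxolan-2-yl)-2-fluorophenyl]propanoyl}-1,3-oxazolidin-2-one | O=C(N1[C@@H](Cc2ccccc2)COC1=O)[C@@H](c1cc(ccc1F)C1OCCO1)[C@H](OB(CCCC)CCCC)c1ccc(OCc2ccccc2)cc1 | intermediate (not isolated)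
11 | (4S)-4-benzyl-3-{(2S,3S)-3-[4-(benzyloxy)phenyl]-2-[5-(1,3-dioxolan-2-yl)-2-fluorophenyl]-3-hydroxypropanoyl}-1,3-oxazolidin-2-one | O=C(N1[C@@H](Cc2ccccc2)COC1=O)[C@@H](c1cc(ccc1F)C1OCCO1)[C@H](O)c1ccc(OCc2ccccc2)cc1 | intermediate
12 | (2S,3S)-3-[4-(benzyloxy)phenyl]-2-[5-(1,3-dioxolan-2-yl)-2-fluorophenyl]-3-hydroxypropaneperoxoic acid | OOC(=O)[C@@H](c1cc(ccc1F)C1OCCO1)[C@H](O)c1ccc(OCc2ccccc2)cc1 | intermediate (not isolated)
13 | (2S,3S)-3-[4-(benzyloxy)phenyl]-2-[5-(1,3-dioxolan-2-yl)-2-fluorophenyl]-3-hydroxypropanoic acid | OC(=O)[C@@H](c1cc(ccc1F)C1OCCO1)[C@H](O)c1ccc(OCc2ccccc2)cc1 | intermediate (not isolated)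
14 | (2S,3S)-3-[4-(benzyloxy)phenyl]-2-(2-fluoro-5-formylphenyl)-3-hydroxypropanoic acid | O=Cc1ccc(F)c(c1)[C@H](C(=O)O)[C@@H](c1ccc(OCc2ccccc2)cc1)O | intermediate
15 | (2S,3S)-2-[4-(benzyloxy)phenyl]-5-formyl-2,3-dihydro-1-benzofuran-3-carboxylic acid | O=Cc1ccc2c(c1)[C@H](C(=O)O)[C@@H](c1ccc(OCc3ccccc3)cc1)O2 | intermediate
16 | 4-bromobenzene-1,3-diol | Oc1ccc(Br)c(O)c1 | starting material
17 | 2,4-bis(benzyloxy)-1-bromobenzene | Brc1ccc(OCc2ccccc2)cc1OCc1ccccc1 | intermediate
18 | (2S,3S)-2-[4-(benzyloxy)phenyl]-5-formyl-2,3-dihydro-1-benzofuran-3-carbonyl chloride | O=Cc1ccc2c(c1)[C@H](C(=O)Cl)[C@@H](c1ccc(OCc3ccccc3)cc1)O2 | intermediate (not isolated)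
19 | [2,4-bis(benzyloxy)phenyl]zinc chloride | Cl[Zn]c1ccc(OCc2ccccc2)cc1OCc1ccccc1 | intermediate (not isolated)
20 | (2S,3S)-3-[2,4-bis(benzyloxy)benzoyl]-2-[4-(benzyloxy)phenyl]-2,3-dihydro-1-benzofuran-5-carbaldehyde | O=Cc1ccc2c(c1)[C@H](C(=O)c1ccc(OCc3ccccc3)cc1OCc1ccccc1)[C@@H](c1ccc(OCc3ccccc3)cc1)O2 | intermediate
21 | 1-(2,4-dihydroxyphenyl)ethan-1-one | CC(=O)c1ccc(O)cc1O | starting material
22 | 1-[2,4-bis(benzyloxy)phenyl]ethan-1-one | CC(=O)c1ccc(OCc2ccccc2)cc1OCc1ccccc1 | intermediate
23 | 1-[2,4-bis(benzyloxy)phenyl]-2-bromoethan-1-one | BrCC(=O)c1ccc(OCc2ccccc2)cc1OCc1ccccc1 | intermediate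
24 | {2-[2,4-bis(benzyloxy)phenyl]-2-oxoethyl}triphenylphosphonium bromide | [Br-].O=C(C[P+](c1ccccc1)(c1ccccc1)c1ccccc1)c1ccc(OCc2ccccc2)cc1OCc1ccccc1 | intermediate (not isolated)
25 | 1-[2,4-bis(benzyloxy)phenyl]-2-(triphenyl-λ5-phosphanylidene)ethan-1-one | O=C(C=P(c1ccccc1)(c1ccccc1)c1ccccc1)c1ccc(OCc2ccccc2)cc1OCc1ccccc1 | intermediate
26 | (2E)-1-[2,4-bis(benzyloxy)phenyl]-3-{(2S,3S)-3-[2,4-bis(benzyloxy)benzoyl]-2-[4-(benzyloxy)phenyl]-2,3-dihydro-1-benzofuran-5-yl}prop-2-en-1-one | O=C(/C=C/c1ccc2c(c1)[C@H](C(=O)c1ccc(OCc3ccccc3)cc1OCc1ccccc1)[C@@H](c1ccc(OCc3ccccc3)cc1)O2)c1ccc(OCc2ccccc2)cc1OCc1ccccc1 | intermediate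
27 | 1-(2,4-dihydroxyphenyl)-3-[(2S,3S)-3-(2,4-dihydroxybenzoyl)-2-(4-hydroxyphenyl)-2,3-dihydro-1-benzofuran-5-yl]propan-1-one | O=C(CCc1ccc2c(c1)[C@H](C(=O)c1ccc(O)cc1O)[C@@H](c1ccc(O)cc1)O2)c1ccc(O)cc1O | target

## Step count and least certain steps

Total step count: 14. Longest linear sequence: 10 (steps 1 to 7, 9, 13 and 14). Compound 2 is also a catalogue compound; buying it would shorten both numbers by one.

Step 7 (key step). The hydroxyl group may be ionised too little by carbonate for a useful rate. Raising the temperature may then bring on retro-aldol fragmentation, arylation of the carboxylate oxygen, or displacement of fluoride by adventitious nucleophiles. The fallback makes O1–C7a by copper catalysis from a bromide and introduces the formyl group afterwards. It sets out from 5 and 8 and returns at 15.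
- 5 would be acylated with purchased (2,5-dibromophenyl)acetic acid (PivCl, Et3N, LiCl) to (4S)-4-benzyl-3-[2-(2,5-dibromophenyl)acetyl]-1,3-oxazolidin-2-one F1.
- The boron syn-aldol with 8 under the conditions of step 5 would give (4S)-4-benzyl-3-{(2S,3S)-3-[4-(benzyloxy)phenyl]-2-(2,5-dibromophenyl)-3-hydroxypropanoyl}-1,3-oxazolidin-2-one F2.
- LiOH/H2O2 would give (2S,3S)-3-[4-(benzyloxy)phenyl]-2-(2,5-dibromophenyl)-3-hydroxypropanoic acid F3.
- CuI, 3,4,7,8-tetramethyl-1,10-phenanthroline and Cs2CO3 in toluene at 90 °C should close the ring at the ortho bromide to (2S,3S)-2-[4-(benzyloxy)phenyl]-5-bromo-2,3-dihydro-1-benzofuran-3-carboxylic acid F4.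
- Bromine–lithium exchange on the lithium carboxylate (n-BuLi, THF, −78 °C) and quenching with DMF would then give 15.

Step 2. Transmetalation of the zinc enolate may be slow, so that protodebromination or self-condensation of the reagent takes over. The fallback is arylation of a soft malonate enolate followed by dealkoxycarbonylation. It sets out from 2 and returns at 3. Diethyl malonate, Pd(OAc)2, t-Bu3P·HBF4 and K3PO4 in toluene at 90 °C would give diethyl 2-[5-(1,3-dioxolan-2-yl)-2-fluorophenyl]propanedioate F5. Krapcho dealkoxycarbonylation (LiCl, wet DMSO, 140 °C) is neutral and spares the acetal, and would give 3.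

Step 6. The α-aryl aldol may undergo retro-aldol cleavage or attack at the ring carbonyl of the auxiliary under the basic peroxide. The later acid stage may ionise the alkoxybenzylic carbinol, with epimerisation or dehydration. The fallback blocks the retro-aldol pathway by temporary protection. It sets out from 11 and returns at 14.
- TESCl and imidazole in DMF would give (4S)-4-benzyl-3-{(2S,3S)-3-[4-(benzyloxy)phenyl]-2-[5-(1,3-dioxolan-2-yl)-2-fluorophenyl]-3-[(triethylsilyl)oxy]propanoyl}-1,3-oxazolidin-2-one F6.
- LiOH/H2O2 would give (2S,3S)-3-[4-(benzyloxy)phenyl]-2-[5-(1,3-dioxolan-2-yl)-2-fluorophenyl]-3-[(triethylsilyl)oxy]propanoic acid F7.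
- A single brief treatment with 1 M HCl in THF would remove the silyl ether and the acetal together to give 14.

Step 9. The acid chloride may lose configuration at C3 through enolisation, the acylpalladium species may decarbonylate, or the arylzinc may add to the formyl group if the coupling is slow. The fallback is a Fukuyama coupling of an isolable thioester. It sets out from 15 and returns at 20. EtSH, EDC·HCl and DMAP (cat.) in CH2Cl2 at 0 °C would give S-ethyl (2S,3S)-2-[4-(benzyloxy)phenyl]-5-formyl-2,3-dihydro-1-benzofuran-3-carbothioate F8. Coupling of F8 with 19 under PdCl2(PPh3)2 in THF/toluene at rt should give 20 with the aldehyde untouched.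

Step 14. Hydrogenolysis may go on to the benzylic O1–C2 bond once the benzyl ethers are gone, an aryl ketone may be reduced, or the ortho benzyl ethers may be cleaved incompletely. The fallback separates the two reductions. It sets out from 26 and returns at 27. Conjugate reduction with [(Ph3P)CuH]6 (cat.) and PhSiH3 in toluene at rt cannot cleave C–O bonds. It would give 1-[2,4-bis(benzyloxy)phenyl]-3-{(2S,3S)-3-[2,4-bis(benzyloxy)benzoyl]-2-[4-(benzyloxy)phenyl]-2,3-dihydro-1-benzofuran-5-yl}propan-1-one F9. Transfer hydrogenolysis with Pd(OH)2/C and a measured amount of 1,4-cyclohexadiene in EtOAc/EtOH at rt would then remove the benzyl groups with a limited supply of hydrogen to give 27.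

## Further compounds

F1 | step 7 | (4S)-4-benzyl-3-[2-(2,5-dibromophenyl)acetyl]-1,3-oxazolidin-2-one | O=C(Cc1cc(Br)ccc1Br)N1[C@@H](Cc2ccccc2)COC1=O
F2 | step 7 | (4S)-4-benzyl-3-{(2S,3S)-3-[4-(benzyloxy)phenyl]-2-(2,5-dibromophenyl)-3-hydroxypropanoyl}-1,3-oxazolidin-2-one | O=C(N1[C@@H](Cc2ccccc2)COC1=O)[C@@H](c1cc(Br)ccc1Br)[C@H](O)c1ccc(OCc2ccccc2)cc1
F3 | step 7 | (2S,3S)-3-[4-(benzyloxy)phenyl]-2-(2,5-dibromophenyl)-3-hydroxypropanoic acid | OC(=O)[C@@H](c1cc(Br)ccc1Br)[C@H](O)c1ccc(OCc2ccccc2)cc1
F4 | step 7 | (2S,3S)-2-[4-(benzyloxy)phenyl]-5-bromo-2,3-dihydro-1-benzofuran-3-carboxylic acid | Brc1ccc2c(c1)[C@H](C(=O)O)[C@@H](c1ccc(OCc3ccccc3)cc1)O2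
F5 | step 2 | diethyl 2-[5-(1,3-dioxolan-2-yl)-2-fluorophenyl]propanedioate | CCOC(=O)C(C(=O)OCC)c1cc(ccc1F)C1OCCO1
F6 | step 6 | (4S)-4-benzyl-3-{(2S,3S)-3-[4-(benzyloxy)phenyl]-2-[5-(1,3-dioxolan-2-yl)-2-fluorophenyl]-3-[(triethylsilyl)oxy]propanoyl}-1,3-oxazolidin-2-one | O=C(N1[C@@H](Cc2ccccc2)COC1=O)[C@@H](c1cc(ccc1F)C1OCCO1)[C@H](O[Si](CC)(CC)CC)c1ccc(OCc2ccccc2)cc1
F7 | step 6 | (2S,3S)-3-[4-(benzyloxy)phenyl]-2-[5-(1,3-dioxolan-2-yl)-2-fluorophenyl]-3-[(triethylsilyl)oxy]propanoic acid | OC(=O)[C@@H](c1cc(ccc1F)C1OCCO1)[C@H](O[Si](CC)(CC)CC)c1ccc(OCc2ccccc2)cc1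
F8 | step 9 | S-ethyl (2S,3S)-2-[4-(benzyloxy)phenyl]-5-formyl-2,3-dihydro-1-benzofuran-3-carbothioate | O=Cc1ccc2c(c1)[C@H](C(=O)SCC)[C@@H](c1ccc(OCc3ccccc3)cc1)O2
F9 | step 14 | 1-[2,4-bis(benzyloxy)phenyl]-3-{(2S,3S)-3-[2,4-bis(benzyloxy)benzoyl]-2-[4-(benzyloxy)phenyl]-2,3-dihydro-1-benzofuran-5-yl}propan-1-one | O=C(CCc1ccc2c(c1)[C@H](C(=O)c1ccc(OCc3ccccc3)cc1OCc1ccccc1)[C@@H](c1ccc(OCc3ccccc3)cc1)O2)c1ccc(OCc2ccccc2)cc1OCc1ccccc1
A1 | alternative 1 | methyl (2S,3S)-trans-5-bromo-2-[4-(tosyloxy)phenyl]-2,3-dihydro-1-benzofuran-3-carboxylate | Brc1ccc2c(c1)[C@H](C(=O)OC)[C@@H](c1ccc(OS(=O)(=O)c3ccc(C)cc3)cc1)O2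
A2 | alternative 1 | (2S)-6-bromo-2-[4-(tosyloxy)phenyl]-2,3-dihydro-4H-chromen-4-one | O=C1C[C@@H](c2ccc(OS(=O)(=O)c3ccc(C)cc3)cc2)Oc2ccc(Br)cc12
A3 | alternative 2 | (2S,3S)-3-[2,4-bis(benzyloxy)benzoyl]-2-[4-(benzyloxy)phenyl]-2,3-dihydro-4H-furo[3,2-c]pyran-4-one | O=C1OC=CC2=C1[C@H](C(=O)c1ccc(OCc3ccccc3)cc1OCc1ccccc1)[C@@H](c1ccc(OCc3ccccc3)cc1)O2
A4 | alternative 2 | propynal | C#CC=O
A5 | alternative 2 | (2S,3S)-3-[2,4-bis(benzyloxy)benzoyl]-2-[4-(benzyloxy)phenyl]-2,3-dihydro-1-benzofuran-5-carbaldehyde | O=Cc1ccc2c(c1)[C@H](C(=O)c1ccc(OCc3ccccc3)cc1OCc1ccccc1)[C@@H](c1ccc(OCc3ccccc3)cc1)O2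
A6 | alternative 3 | 1-[2,4-bis(benzyloxy)phenyl]-2-(5-bromo-2-hydroxyphenyl)-3-(4-hydroxyphenyl)prop-2-en-1-one | O=C(C(=Cc1ccc(O)cc1)c1cc(Br)ccc1O)c1ccc(OCc2ccccc2)cc1OCc1ccccc1
A7 | alternative 3 | 4-{3-[2,4-bis(benzyloxy)phenyl]-2-(5-bromo-2-hydroxyphenyl)-3-oxopropylidene}cyclohexa-2,5-dien-1-one | O=C1C=CC(=CC(c2cc(Br)ccc2O)C(=O)c2ccc(OCc3ccccc3)cc2OCc2ccccc2)C=C1
A8 | alternative 3 | [2,4-bis(benzyloxy)phenyl][(2S,3S)-5-bromo-2-(4-hydroxyphenyl)-2,3-dihydro-1-benzofuran-3-yl]methanone | Brc1ccc2c(c1)[C@H](C(=O)c1ccc(OCc3ccccc3)cc1OCc1ccccc1)[C@@H](c1ccc(O)cc1)O2
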